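**Assumption:** the target (polycitone B) has no stereocentre and is achiral, so no stereocontrol is needed; the structure is made exactly as written in the SMILES.

## Retrosynthetic overview

1. Target ⇐ fourfold O-demethylation and eightfold ortho-bromination of the tetra(4-methoxyphenyl) 2,5-diaroyl-3,4-diarylpyrrole.
2. Pyrrole ⇐ Paal–Knorr condensation of ammonia with a 1,3,4,6-tetraaryl-hexane-1,2,5,6-tetraone (inner carbonyls become C2 and C5).
3. Tetraone ⇐ central C3–C4 bond by oxidative homocoupling of two 1,3-diarylpropane-1,2-dione enolates; one is converted in the flask into its α-iodo derivative, whose α-carbon is electrophilic (enolonium equivalent).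
4. 1,2-Dione ⇐ Darzens condensation and epoxy-ketone rearrangement from 2-bromo-4'-methoxyacetophenone and 4-methoxybenzaldehyde.
5. Ring order: the four benzene rings are bought; the pyrrole is the only ring built, in the key step.

## Route

**Step 1**
Reactants: 1 2-bromo-1-(4-methoxyphenyl)ethanone; 2 4-methoxybenzaldehyde
Product: 5 1,3-bis(4-methoxyphenyl)propane-1,2-dione, via bromohydrin alkoxide 3 (not isolated), via trans-epoxy ketone 4 (not isolated)
Conditions: NaOEt (1.05 equiv), EtOH, 0 °C to rt; then NaOEt (1.1 equiv), reflux, 20 min; aq HCl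
Reagents that add atoms: none
Why: Darzens condensation (aldol of the bromoketone enolate onto the aldehyde, then intramolecular SN2 of alkoxide 3) gives trans-epoxy ketone 4, which the same alkoxide base isomerises to the 1,2-diketone (base-mediated epoxy ketone to diosphenol rearrangement, driven by formation of the stabilised enolate of 5); the transient stereocentres of 3 and 4 are erased in 5, so their configuration is irrelevant.

**Step 2**
Reactants: 5 1,3-bis(4-methoxyphenyl)propane-1,2-dione (2 equiv)
Product: 8 [3,4-bis(4-methoxyphenyl)-1H-pyrrole-2,5-diyl]bis[(4-methoxyphenyl)methanone], via alpha-iodo diketone 6 (not isolated), via tetraketone 7 (not isolated)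
Conditions: NaH (1.05 equiv), THF, 0 °C; I2 (0.5 equiv), −78 °C to rt; then NH4OAc (10 equiv), AcOH, 70 °C
Reagents that add atoms: ammonium acetate, CC(=O)[O-].[NH4+]
Why: Proposed new method: C-iodination of the sodium enolate of 5 gives the α-iodo-1,2-diketone 6, an enolonium equivalent with an electrophilic benzylic α-carbon, and a second enolate displaces iodide there to join two normally nucleophilic α-carbons as tetraketone 7 (the future C3–C4 bond; the meso/dl ratio is irrelevant because both stereocentres are lost on aromatisation), after which NH4OAc condenses with the two inner, more electrophilic, 1,4-related carbonyls in a Paal–Knorr pyrrole synthesis; the closest known reaction type is the I2-mediated oxidative dimerisation of arylpyruvate enolates followed by ammonia condensation to 3,4-diarylpyrrole-2,5-dicarboxylates.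

**Step 3**
Reactants: 8 [3,4-bis(4-methoxyphenyl)-1H-pyrrole-2,5-diyl]bis[(4-methoxyphenyl)methanone]
Product: 10 [3,4-bis(3,5-dibromo-4-hydroxyphenyl)-1H-pyrrole-2,5-diyl]bis[(3,5-dibromo-4-hydroxyphenyl)methanone], via tetraphenol 9 (not isolated)
Conditions: BBr3 (10 equiv), CH2Cl2, −78 °C to rt; MeOH, 0 °C, evaporate; then Br2 (8.2 equiv), AcOH, rt
Reagents that add atoms: bromine, BrBr
Why: BBr3 cleaves the four aryl methyl ethers (Lewis acid-mediated ether cleavage) and, after methanolysis of the aryl borates, the four para-substituted phenols undergo exhaustive ortho,ortho-dibromination by electrophilic aromatic substitution, while the fully substituted, doubly acyl-deactivated pyrrole and the diaryl ketones are inert; no stereocentre is involved.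

## Compound list

1 | 2-bromo-1-(4-methoxyphenyl)ethanone | COc1ccc(cc1)C(=O)CBr | starting material
2 | 4-methoxybenzaldehyde | COc1ccc(C=O)cc1 | starting material
3 | 2-bromo-3-hydroxy-1,3-bis(4-methoxyphenyl)propan-1-one (racemic diastereomer mixture, present as its sodium alkoxide) | COc1ccc(cc1)C(=O)C(Br)C(O)c1ccc(OC)cc1 | intermediate (not isolated)
4 | (4-methoxyphenyl)[(2R*,3S*)-3-(4-methoxyphenyl)oxiran-2-yl]methanone (racemic trans-epoxide, one enantiomer drawn) | COc1ccc(cc1)C(=O)[C@@H]1O[C@H]1c1ccc(OC)cc1 | intermediate (not isolated)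
5 | 1,3-bis(4-methoxyphenyl)propane-1,2-dione (exists largely as the Z-enol) | COc1ccc(CC(=O)C(=O)c2ccc(OC)cc2)cc1 | intermediate
6 | 3-iodo-1,3-bis(4-methoxyphenyl)propane-1,2-dione (racemic) | COc1ccc(cc1)C(I)C(=O)C(=O)c1ccc(OC)cc1 | intermediate (not isolated)
7 | 1,3,4,6-tetrakis(4-methoxyphenyl)hexane-1,2,5,6-tetraone (meso/dl mixture) | COc1ccc(cc1)C(=O)C(=O)C(c1ccc(OC)cc1)C(c1ccc(OC)cc1)C(=O)C(=O)c1ccc(OC)cc1 | intermediate (not isolated)
8 | [3,4-bis(4-methoxyphenyl)-1H-pyrrole-2,5-diyl]bis[(4-methoxyphenyl)methanone] | COc1ccc(cc1)C(=O)c1[nH]c(C(=O)c2ccc(OC)cc2)c(-c2ccc(OC)cc2)c1-c1ccc(OC)cc1 | intermediate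
9 | [3,4-bis(4-hydroxyphenyl)-1H-pyrrole-2,5-diyl]bis[(4-hydroxyphenyl)methanone] | Oc1ccc(cc1)C(=O)c1[nH]c(C(=O)c2ccc(O)cc2)c(-c2ccc(O)cc2)c1-c1ccc(O)cc1 | intermediate (not isolated)
10 | [3,4-bis(3,5-dibromo-4-hydroxyphenyl)-1H-pyrrole-2,5-diyl]bis[(3,5-dibromo-4-hydroxyphenyl)methanone] (polycitone B) | O=C(c1cc(Br)c(O)c(Br)c1)c1[nH]c(C(=O)c2cc(Br)c(O)c(Br)c2)c(-c2cc(Br)c(O)c(Br)c2)c1-c1cc(Br)c(O)c(Br)c1 | target

## Totals

Total step count: 3. Longest linear sequence: 3.

## Steps most likely to fail, with fallbacks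

With three steps, all three carry risk; step 2 is the riskiest, then step 1, then step 3.

**Step 1 (one-pot Darzens and rearrangement).** The risk is over-reaction of the dione under hot alkoxide (benzilic-type rearrangement or acyl cleavage) or incomplete isomerisation of the epoxide. The fallback sets out from 2 and makes 5 by α-oxidation of a saturated ketone instead of by epoxide rearrangement. Claisen–Schmidt condensation of 2 with commercial 1-(4-methoxyphenyl)ethanone (NaOH, EtOH) gives (E)-1,3-bis(4-methoxyphenyl)prop-2-en-1-one F1. Hydrogenation of the alkene (H2, Pd/C, EtOAc) gives 1,3-bis(4-methoxyphenyl)propan-1-one F2. Nitrosation at the only enolisable ketone α-position (isopentyl nitrite, HCl, Et2O) gives (E)-2-(hydroxyimino)-1,3-bis(4-methoxyphenyl)propan-1-one F3. Deoximation by oxime exchange with aqueous formaldehyde and HCl then comes back to the route at 5.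

**Step 2 (oxidative enolate homocoupling and Paal–Knorr).** The risks are O- instead of C-coupling, proton transfer from 7 to unreacted enolate with over-oxidation, and competing six-membered condensation onto an outer aroyl carbonyl. The fallback sets out from 2 and builds the pyrrole from an arylpyruvic acid, attaching the aroyl groups afterwards. Erlenmeyer–Plöchl condensation of 2 with N-acetylglycine (Ac2O, NaOAc, 100 °C) gives (Z)-4-(4-methoxybenzylidene)-2-methyloxazol-5(4H)-one F4. Hydrolysis in refluxing aqueous HCl gives 3-(4-methoxyphenyl)-2-oxopropanoic acid F5. Its dianion (n-BuLi, 2 equiv, THF, −78 °C) is dimerised with I2 (0.5 equiv) and condensed with NH3 to give 3,4-bis(4-methoxyphenyl)-1H-pyrrole-2,5-dicarboxylic acid F6. Double decarboxylation in refluxing 2-aminoethanol gives 3,4-bis(4-methoxyphenyl)-1H-pyrrole F7. Twofold Friedel–Crafts acylation at the free 2- and 5-positions with 4-methoxybenzoyl chloride (SnCl4, 1,2-dichloroethane, reflux) comes back to the route at 8.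

**Step 3 (telescoped demethylation and octabromination).** The risks are incomplete bromination in the presence of boron residues, or oxidation and ipso-substitution of the electron-rich tetraphenol by the large excess of Br2. The fallback sets out from 8 and splits the halogenation so that half of the bromines are installed on the robust methyl ethers and each intermediate is isolated. Bromination of 8 (Br2, 4.2 equiv, AcOH, NaOAc, 60 °C) puts one bromine ortho to each methoxy group to give [3,4-bis(3-bromo-4-methoxyphenyl)-1H-pyrrole-2,5-diyl]bis[(3-bromo-4-methoxyphenyl)methanone] F8. Demethylation with BBr3 (CH2Cl2, then aqueous work-up) gives [3,4-bis(3-bromo-4-hydroxyphenyl)-1H-pyrrole-2,5-diyl]bis[(3-bromo-4-hydroxyphenyl)methanone] F9. Bromination of the one remaining ortho position of each phenol (Br2, 4.1 equiv, AcOH, rt) comes back to the route at 10.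

## Further compounds

F1 | step 1 | (E)-1,3-bis(4-methoxyphenyl)prop-2-en-1-one | COc1ccc(/C=C/C(=O)c2ccc(OC)cc2)cc1
F2 | step 1 | 1,3-bis(4-methoxyphenyl)propan-1-one | COc1ccc(CCC(=O)c2ccc(OC)cc2)cc1
F3 | step 1 | (E)-2-(hydroxyimino)-1,3-bis(4-methoxyphenyl)propan-1-one | COc1ccc(C/C(=N\O)C(=O)c2ccc(OC)cc2)cc1
F4 | step 2 | (Z)-4-(4-methoxybenzylidene)-2-methyloxazol-5(4H)-one | COc1ccc(/C=C2\N=C(C)OC2=O)cc1
F5 | step 2 | 3-(4-methoxyphenyl)-2-oxopropanoic acid | COc1ccc(CC(=O)C(=O)O)cc1
F6 | step 2 | 3,4-bis(4-methoxyphenyl)-1H-pyrrole-2,5-dicarboxylic acid | COc1ccc(cc1)-c1c(C(=O)O)[nH]c(C(=O)O)c1-c1ccc(OC)cc1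
F7 | step 2 | 3,4-bis(4-methoxyphenyl)-1H-pyrrole | COc1ccc(cc1)-c1c[nH]cc1-c1ccc(OC)cc1
F8 | step 3 | [3,4-bis(3-bromo-4-methoxyphenyl)-1H-pyrrole-2,5-diyl]bis[(3-bromo-4-methoxyphenyl)methanone] | COc1ccc(cc1Br)C(=O)c1[nH]c(C(=O)c2ccc(OC)c(Br)c2)c(-c2ccc(OC)c(Br)c2)c1-c1ccc(OC)c(Br)c1
F9 | step 3 | [3,4-bis(3-bromo-4-hydroxyphenyl)-1H-pyrrole-2,5-diyl]bis[(3-bromo-4-hydroxyphenyl)methanone] | Oc1ccc(cc1Br)C(=O)c1[nH]c(C(=O)c2ccc(O)c(Br)c2)c(-c2ccc(O)c(Br)c2)c1-c1ccc(O)c(Br)c1
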